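**Retrosynthetic overview**
1. The target (R)-chromenol comes from its O6 triisopropylsilyl ether by desilylation.
2. The pyran ring is opened at C4–C4a and C3–C2, giving an o-bromoaryl 1-alkylvinyl ether and ethyne; a palladium domino (ethyne carbopalladation, asymmetric 6-exo Heck insertion, formate reduction) joins them. The pyran ring is the only ring made; the benzene ring is bought as a quinone.
3. Enabling feature: C2 of the pyran ring is quaternary, carries a CH3 group and is tied through O1 to C8a. The CH3 can therefore be the =CH2 end of an aryl enol ether, so ring closure leaves palladium on a carbon without β-hydrogen (reduction to CH3), and the cis C3=C4 bond is what syn addition to ethyne gives.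
4. The enol ether comes from Chan–Lam O-alkenylation of a bromophenol with the alkenylboronate of the all-E C43 methyl ketone; the ketone comes from solanesol by excision of C1–C2 (epoxidation, periodate).
5. The bromophenol comes from 2,3-dimethyl-1,4-benzoquinone by HBr addition and selective silylation.

Key step: step 8

Remark: commercial solanesol is taken as the all-E nonaprenol, so the seven E double bonds of the side chain are bought and carried through unchanged. R below denotes the C41 chain (3E,7E,11E,15E,19E,23E,27E)-4,8,12,16,20,24,28,32-octamethyltritriaconta-3,7,11,15,19,23,27,31-octaen-1-yl.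

Step 1
Reactants: 1 solanesol (all-E nonaprenol)
Product: 2 racemic trans-2,3-epoxysolanesol
Conditions: VO(acac)2 (2 mol%), t-BuOOH (1.2 equiv, in decane), CH2Cl2, 0 °C to rt
Reagents that add atoms: tert-butyl hydroperoxide, CC(C)(C)OO
Why: Hydroxyl-directed vanadium-catalysed epoxidation (Sharpless–Michaelson type) should oxidise only the allylic-alcohol double bond among the nine trisubstituted alkenes, and the racemic epoxide suffices because both epoxide carbons are cleaved in step 2.

Step 2
Reactants: 2 racemic trans-2,3-epoxysolanesol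
Product: 4 all-E C43 methyl ketone R–C(=O)CH3 (6,10,14,18,22,26,30,34-octamethylpentatriaconta-5,9,13,17,21,25,29,33-octaen-2-one), via racemic 1,2,3-triol 3 (not isolated)
Conditions: H5IO6 (2.2 equiv), THF/Et2O/H2O, 0 °C
Reagents that add atoms: water, O
Why: Periodic acid should hydrolyse the epoxy alcohol at its tertiary carbon to the triol and cleave both glycol bonds (Malaprade cleavage), so that C3 of solanesol becomes the ketone carbon while the isolated alkenes stay untouched at 0 °C.

Step 3
Reactants: 4 all-E C43 methyl ketone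
Product: 6 alkenyl triflate R–C(=CH2)OTf, via lithium enolate 5 (not isolated)
Conditions: LDA (1.1 equiv), THF, −78 °C; then PhNTf2, −78 to 0 °C
Reagents that add atoms: N-phenylbis(trifluoromethanesulfonimide), O=S(=O)(N(c1ccccc1)S(=O)(=O)C(F)(F)F)C(F)(F)F
Why: Kinetic deprotonation of a methyl ketone by LDA occurs at the CH3 group, and O-sulfonylation of the terminal enolate should give the 1,1-disubstituted enol triflate.

Step 4
Reactants: 6 alkenyl triflate
Product: 7 alkenyl pinacol boronate R–C(=CH2)Bpin
Conditions: B2pin2 (1.1 equiv), PdCl2(PPh3)2 (3 mol%), PPh3 (6 mol%), KOPh (1.5 equiv), toluene, 50 °C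
Reagents that add atoms: bis(pinacolato)diboron, CC1(C)OB(OC1(C)C)B1OC(C)(C)C(C)(C)O1
Why: Miyaura borylation of 1-alkenyl triflates with phenoxide as base is established and should leave the unactivated chain alkenes alone.

Step 5
Reactants: 8 2,3-dimethyl-1,4-benzoquinone
Product: 9 2-bromo-5,6-dimethylbenzene-1,4-diol
Conditions: 48% aq. HBr, CHCl3, 0 °C to rt; aq. Na2S2O4 wash
Reagents that add atoms: hydrogen bromide, Br
Why: 1,4-Hydrobromination of a quinone followed by enolisation gives the bromohydroquinone, and the two free ring positions of 8 are equivalent, so only one regioisomer can form.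

Step 6
Reactants: 9 2-bromo-5,6-dimethylbenzene-1,4-diol
Product: 10 6-bromo-2,3-dimethyl-4-(triisopropylsilyloxy)phenol
Conditions: TIPSCl (1.05 equiv), imidazole, DMF, 0 °C
Reagents that add atoms: triisopropylsilyl chloride, CC(C)[Si](Cl)(C(C)C)C(C)C
Why: Sterically controlled silylation should take the hydroxyl flanked by H and CH3 and leave free the hydroxyl flanked by Br and CH3, which is the one needed next to the bromide.

Step 7
Reactants: 7 alkenyl pinacol boronate; 10 6-bromo-2,3-dimethyl-4-(triisopropylsilyloxy)phenol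
Product: 11 aryl enol ether R–C(=CH2)–O–Ar (Ar = 6-bromo-2,3-dimethyl-4-triisopropylsilyloxyphenyl)
Conditions: Cu(OAc)2 (2 equiv), Et3N (3 equiv), 4 Å MS, CH2Cl2, dry air, rt
Reagents that add atoms: none
Why: Chan–Lam–Evans O-alkenylation (boron-to-copper transmetalation at divalent copper, then C–O reductive elimination) runs at room temperature and, unlike a palladium C–O coupling, should not touch the aryl bromide.

Step 8
Reactants: 11 aryl enol ether; 12 ethyne
Product: 16 (R)-2,7,8-trimethyl-2-R-6-(triisopropylsilyloxy)-2H-chromene, via arylpalladium bromide 13 (not isolated), via Z-alkenylpalladium bromide 14 (not isolated), via neopentyl-type alkylpalladium bromide 15 (not isolated)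
Conditions: Pd2(dba)3 (2.5 mol%), BINAP (6 mol%, one antipode), ethyne (1 atm, balloon), HCO2Na (2 equiv), DMF, 60 °C, dark
Reagents that add atoms: none
Why: Proposed new method: oxidative addition of the C–Br bond of 11 to zerovalent palladium gives 13, syn carbopalladation of ethyne forms the C4–C4a bond and the Z-alkenylpalladium 14, and 6-exo-trig migratory insertion into the 1,1-disubstituted enol ether forms the C3–C2 bond, closes the pyran ring and leaves the alkylpalladium 15 on the former =CH2 carbon, which has no β-hydrogen and is reduced by formate (ligand exchange, loss of CO2, C–H reductive elimination) to the 2-methyl group. The closest known reaction types are Larock-type carboannulation cascades in which intermolecular alkyne insertion precedes an intramolecular Heck insertion, the cyclisation–anion capture of neopentyl-type alkylpalladium species by formate, and enantioselective reductive Heck cyclisations that build quaternary centres from 1,1-disubstituted alkenes; their combination with ethyne and an aryl enol ether acceptor to give a 2H-chromene has not been shown. C2, the only new stereocentre, is set in the insertion step by the chiral bisphosphine on the alkenylpalladium, which must tell apart the two faces of an alkene whose reacting carbon carries the tethering oxygen and the C41 chain and whose other end is =CH2, so no methyl-versus-methylene discrimination is asked of it; BINAP is the first choice and the antipode that delivers 2R is to be fixed in a pilot run. The step needs ethyne insertion to outrun both formate reduction of 13 and its geometrically poor 4-exo or 5-endo closure, a single ethyne insertion, and C–C bond formation at the oxygen-bearing alkene carbon: the first is served by the unhindered alkyne and sparingly soluble HCO2Na, the second by the intramolecular 6-exo step at low ethyne pressure, the third by the exo geometry together with the preference of cationic palladium for the α-carbon of enol ethers. The absence of amine base and of copper should keep ethyne from entering as an acetylide, and the eight trisubstituted chain alkenes are too hindered to insert.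

Step 9
Reactants: 16 (R)-2,7,8-trimethyl-2-R-6-(triisopropylsilyloxy)-2H-chromene
Product: 17 Plastochromenol-8, (R)-2,7,8-trimethyl-2-R-2H-chromen-6-ol
Conditions: TBAF/AcOH (1:1, 1.5 equiv), THF, 0 °C, argon, dark
Reagents that add atoms: none
Why: Fluoride-induced cleavage of the aryl silyl ether, buffered with acetic acid and run without light or air, should free the phenol without oxidising it and without the photochemical ring opening of the 2H-chromene that would scramble C2.

**Compound list**
1 | solanesol, all-E nonaprenol | CC(C)=CCC/C(C)=C/CC/C(C)=C/CC/C(C)=C/CC/C(C)=C/CC/C(C)=C/CC/C(C)=C/CC/C(C)=C/CC/C(C)=C/CO | starting material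
2 | racemic trans-2,3-epoxysolanesol (one enantiomer drawn) | CC(C)=CCC/C(C)=C/CC/C(C)=C/CC/C(C)=C/CC/C(C)=C/CC/C(C)=C/CC/C(C)=C/CC/C(C)=C/CC[C@]1(C)O[C@H]1CO | intermediate
3 | racemic 1,2,3-triol from hydrolysis of 2 (not isolated) | CC(C)=CCC/C(C)=C/CC/C(C)=C/CC/C(C)=C/CC/C(C)=C/CC/C(C)=C/CC/C(C)=C/CC/C(C)=C/CCC(C)(O)C(O)CO | intermediate
4 | all-E C43 methyl ketone R–C(=O)CH3 | CC(C)=CCC/C(C)=C/CC/C(C)=C/CC/C(C)=C/CC/C(C)=C/CC/C(C)=C/CC/C(C)=C/CC/C(C)=C/CCC(C)=O | intermediate
5 | kinetic lithium enolate of 4 (not isolated) | CC(C)=CCC/C(C)=C/CC/C(C)=C/CC/C(C)=C/CC/C(C)=C/CC/C(C)=C/CC/C(C)=C/CC/C(C)=C/CCC(=C)[O-].[Li+] | intermediate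
6 | alkenyl triflate R–C(=CH2)OTf | CC(C)=CCC/C(C)=C/CC/C(C)=C/CC/C(C)=C/CC/C(C)=C/CC/C(C)=C/CC/C(C)=C/CC/C(C)=C/CCC(=C)OS(=O)(=O)C(F)(F)F | intermediate
7 | alkenyl pinacol boronate R–C(=CH2)Bpin | CC(C)=CCC/C(C)=C/CC/C(C)=C/CC/C(C)=C/CC/C(C)=C/CC/C(C)=C/CC/C(C)=C/CC/C(C)=C/CCC(=C)B1OC(C)(C)C(C)(C)O1 | intermediate
8 | 2,3-dimethyl-1,4-benzoquinone | CC1=C(C)C(=O)C=CC1=O | starting material
9 | 2-bromo-5,6-dimethylbenzene-1,4-diol | Oc1cc(Br)c(O)c(C)c1C | intermediate
10 | 6-bromo-2,3-dimethyl-4-(triisopropylsilyloxy)phenol | CC(C)[Si](Oc1cc(Br)c(O)c(C)c1C)(C(C)C)C(C)C | intermediate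
11 | aryl enol ether R–C(=CH2)–O–Ar | CC(C)=CCC/C(C)=C/CC/C(C)=C/CC/C(C)=C/CC/C(C)=C/CC/C(C)=C/CC/C(C)=C/CC/C(C)=C/CCC(=C)Oc1c(Br)cc(O[Si](C(C)C)(C(C)C)C(C)C)c(C)c1C | intermediate
12 | ethyne | C#C | starting material
13 | arylpalladium bromide from 11 (bisphosphine omitted; not isolated) | CC(C)=CCC/C(C)=C/CC/C(C)=C/CC/C(C)=C/CC/C(C)=C/CC/C(C)=C/CC/C(C)=C/CC/C(C)=C/CCC(=C)Oc1c([Pd]Br)cc(O[Si](C(C)C)(C(C)C)C(C)C)c(C)c1C | intermediate
14 | Z-alkenylpalladium bromide (bisphosphine omitted; not isolated) | CC(C)=CCC/C(C)=C/CC/C(C)=C/CC/C(C)=C/CC/C(C)=C/CC/C(C)=C/CC/C(C)=C/CC/C(C)=C/CCC(=C)Oc1c(/C=C\[Pd]Br)cc(O[Si](C(C)C)(C(C)C)C(C)C)c(C)c1C | intermediate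
15 | (2H-chromen-2-yl)methylpalladium bromide (bisphosphine omitted; not isolated) | CC(C)=CCC/C(C)=C/CC/C(C)=C/CC/C(C)=C/CC/C(C)=C/CC/C(C)=C/CC/C(C)=C/CC/C(C)=C/CC[C@]1(C[Pd]Br)C=Cc2cc(O[Si](C(C)C)(C(C)C)C(C)C)c(C)c(C)c2O1 | intermediate
16 | (R)-2,7,8-trimethyl-2-R-6-(triisopropylsilyloxy)-2H-chromene | CC(C)=CCC/C(C)=C/CC/C(C)=C/CC/C(C)=C/CC/C(C)=C/CC/C(C)=C/CC/C(C)=C/CC/C(C)=C/CC[C@]1(C)C=Cc2cc(O[Si](C(C)C)(C(C)C)C(C)C)c(C)c(C)c2O1 | intermediate
17 | Plastochromenol-8 | CC(C)=CCC/C(C)=C/CC/C(C)=C/CC/C(C)=C/CC/C(C)=C/CC/C(C)=C/CC/C(C)=C/CC/C(C)=C/CC[C@]1(C)C=Cc2cc(O)c(C)c(C)c2O1 | target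

**Step count**
Total steps: 9. Longest linear sequence: 7 steps (steps 1, 2, 3, 4, 7, 8, 9 from solanesol); steps 5 and 6 form the arene branch.

**Steps most likely to fail**

Step 8. Formate may reduce 13 or 14 before ring closure, ethyne may insert more than once, 15 may undergo β-aryloxy elimination or close onto the C3=C4 bond, and the facial selectivity at C2 may be poor. The fallback uses known chemistry, sets out from 10 and 1 and comes back at 16; in it C2 is set by an asymmetric O-allylation and the ring is closed at C3=C4. Stille coupling of 10 with tributyl(vinyl)stannane (Pd(PPh3)4, toluene, 90 °C) would give 2,3-dimethyl-4-(triisopropylsilyloxy)-6-vinylphenol F1. Acylation of 1 with methyl chloroformate and pyridine would give solanesyl methyl carbonate F2. Trost asymmetric allylic alkylation of F1 with F2 (Pd2(dba)3·CHCl3, (R,R)-DACH-phenyl Trost ligand or its antipode, CH2Cl2, rt) should attack the tertiary allyl terminus and give the (R)-configured tertiary aryl allyl ether F3. Ring-closing metathesis of the two vinyl groups of F3 with the second-generation Grubbs catalyst (CH2Cl2, 40 °C) would then give 16.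

Step 7. Transmetalation of the α-substituted alkenylboronate to copper may be slow with the doubly ortho-substituted phenol, the electron-rich phenol may be oxidised by divalent copper and air, and the enol ether may hydrolyse on work-up. The fallback replaces C–O coupling by ester methylenation, sets out from 4 and 10 and comes back at 11. The kinetic enolate of 4 (LDA, THF, −78 °C) would be hydroxylated with 2-(phenylsulfonyl)-3-phenyloxaziridine to the 1-hydroxy ketone F4. NaIO4 in THF/H2O would cleave the ketol to the C42 carboxylic acid F5. Esterification with 10 (EDC, DMAP, CH2Cl2) would give the aryl ester F6. Methylenation with the Tebbe reagent Cp2Ti(CH2)(Cl)AlMe2 (THF, pyridine, −40 to 0 °C) would give 11.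

Step 6. Silylation may occur at the wrong hydroxyl or at both. The fallback fixes the regiochemistry by the order of events, sets out from 8 and comes back at 10. Reduction of 8 with Na2S2O4 (EtOAc/H2O) would give 2,3-dimethylhydroquinone F7. Monosilylation of this symmetric diol (TIPSCl, imidazole, DMF) would give 2,3-dimethyl-4-(triisopropylsilyloxy)phenol F8. Ortho-bromination next to the free hydroxyl (N-bromosuccinimide, cat. i-Pr2NH, CH2Cl2, 0 °C) would give 10.

**Further compounds**
F1 | step 8 | 2,3-dimethyl-4-(triisopropylsilyloxy)-6-vinylphenol | C=Cc1cc(O[Si](C(C)C)(C(C)C)C(C)C)c(C)c(C)c1O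
F2 | step 8 | solanesyl methyl carbonate | CC(C)=CCC/C(C)=C/CC/C(C)=C/CC/C(C)=C/CC/C(C)=C/CC/C(C)=C/CC/C(C)=C/CC/C(C)=C/CC/C(C)=C/COC(=O)OC
F3 | step 8 | (R)-tertiary aryl allyl ether ArO–C(CH3)(R)–CH=CH2, Ar = 2,3-dimethyl-4-triisopropylsilyloxy-6-vinylphenyl | CC(C)=CCC/C(C)=C/CC/C(C)=C/CC/C(C)=C/CC/C(C)=C/CC/C(C)=C/CC/C(C)=C/CC/C(C)=C/CC[C@](C)(C=C)Oc1c(C=C)cc(O[Si](C(C)C)(C(C)C)C(C)C)c(C)c1C
F4 | step 7 | 1-hydroxy ketone R–C(=O)CH2OH | CC(C)=CCC/C(C)=C/CC/C(C)=C/CC/C(C)=C/CC/C(C)=C/CC/C(C)=C/CC/C(C)=C/CC/C(C)=C/CCC(=O)CO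
F5 | step 7 | C42 carboxylic acid R–CO2H | CC(C)=CCC/C(C)=C/CC/C(C)=C/CC/C(C)=C/CC/C(C)=C/CC/C(C)=C/CC/C(C)=C/CC/C(C)=C/CCC(=O)O
F6 | step 7 | aryl ester R–C(=O)–O–Ar, Ar = 6-bromo-2,3-dimethyl-4-triisopropylsilyloxyphenyl | CC(C)=CCC/C(C)=C/CC/C(C)=C/CC/C(C)=C/CC/C(C)=C/CC/C(C)=C/CC/C(C)=C/CC/C(C)=C/CCC(=O)Oc1c(Br)cc(O[Si](C(C)C)(C(C)C)C(C)C)c(C)c1C
F7 | step 6 | 2,3-dimethylhydroquinone | Cc1c(C)c(O)ccc1O
F8 | step 6 | 2,3-dimethyl-4-(triisopropylsilyloxy)phenol | Cc1c(C)c(O[Si](C(C)C)(C(C)C)C(C)C)ccc1O
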